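Two free base per coupling: that ratio goes on the board first. This flask's nucleophile is charged with its acid still on.

electrophile 10 mM; free base 1.10 equiv; protonated nucleophile 1.00 equiv; time 4.0 d

    electrophile + nucleophile → acid set free + target (k1 = 91 L mol⁻¹ h⁻¹)
    nucleophile + acid set free ⇌ protonated nucleophile, settled at all times (K2 = 3200 L mol⁻¹)
    acid set free + free base ⇌ salt of the base (K3 = 11000 L mol⁻¹, k3 = 140 L mol⁻¹ h⁻¹)
    free base + target ⇌ idle adduct, settled at all times (K4 = 58 L mol⁻¹)
    electrophile + target → side product (k5 = 2.9 L mol⁻¹ h⁻¹)

- part of the electrophile that has reacted at 4.0 d
- share of the unused nucleophile that is free and not bound as protonated nucleophile, at 4.0 d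

- a species is counted by the electrophile in it: one side product counts as two
- amounts and yields of target count idle adduct too
- run time (flask): 4.0 d

Why two? One free base takes the acid off a protonated nucleophile, and a second takes the acid set free by the coupling.

How far does the base reach, then? Its balance gives the paid coupling, the amount of coupling that the charged free base can pay for: 5.50 mM, half its charge. Free base is the limiting reagent.

Does coupling stop there? No. Beyond it, each coupling leaves two acid unbound, so c(acid set free) grows by two for each coupling. The free share of the unused nucleophile is one over one plus 3200 L mol⁻¹ times c(acid set free).

But how far beyond? Try the mean of the paid coupling and the electrophile charged, 7.75 mM. There c(acid set free) is 4.50 mM and c(nucleophile) is 0.156 mM. Per electrophile, coupling then runs at 0.0142 h⁻¹ and the step to side product at 0.0160 h⁻¹, about the same, so I stop my reckoning there. The free share comes to 6.49%.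

And the electrophile? The part beyond the paid coupling decays at the sum, 0.0302 h⁻¹. I count the whole of 4.0 d, though reaching the paid coupling takes up part of it, so the figure is a rough one. That gives 97.5% reacted.

The forecast says 97.7% and 5.9%, a reacted part about the same as mine and a free share below mine, from its own end tally: “Unused nucleophile is 2.2 mM, with free nucleophile ≈ 0.13 mM”.

The flask gives 97.9% and 5.89%, with 1.8% of the free base left unbound, so the forecast stands. Target plus side product, each side product counted once, makes 7.80 mM coupled. Beyond the paid coupling 5.50 mM, that means 4.60 mM of acid, and 4.99 mM stands there. The reacted part moves by 5 points at 2.28 d, or at 0.722 equiv of protonated nucleophile, so a run there would part from the forecast.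

With 0.440 equiv of free base, the paid coupling falls to 2.20 mM. The same mean gives 7.80 mM of acid and a free share of 3.85%. That neighbour flask computes 9.55 mM and 3.17%.

Its constants stand for no real mixture, and the outcome is calculated.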